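**Plan**

1. Retrosynthesis: cut the two amide C–N bonds, then the N–C bonds of both 2-aminoimidazoles back to chloromethyl ketones and so to carboxyl-level carbons. What remains is an all-trans cyclobutane, with ring carbons labelled Ca (CHO), Cb (CH2NO2), Cc (CH2OBn) and Cd (CO2Me).
2. The cyclobutane is cut at Cb–CH2N and at Ca–Cd, giving nitromethane and an acyclic (E)-enal whose γ-carbon (Cc) bears CH2OBn and whose δ-carbon (Cd) is an α-bromo ester. The enal is cut at its C=C (cross-metathesis) and at the Cc–malonate bond (allylic alkylation).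
3. Enabling feature: Ca and Cd each carry a carboxyl-level carbon (the future imidazole C4) and Cb carries CH2N. A Cb=Ca–C=O unit can therefore take up nitromethane at Cb and make Ca a nucleophile for the ester α-carbon Cd; nitro versus benzyl ether keeps the two arms distinct for the single bromine.
4. Forward: the chain is assembled in steps 1–7, the cyclobutane (the only carbocycle) closes in step 8, both imidazole rings form in step 12, and the pyrrole and bromopyrrole amides are attached in steps 13 and 15.
5. Stereochemistry: Cc comes from the allylic alkylation under [Ir(cod)Cl]2 and a chiral phosphoramidite, Cb from the prolinol ether in step 8, Ca and Cd from the trans-selective ring closure; all-trans is also the thermodynamic arrangement of the two epimerisable centres.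
6. An enal with an amine catalyst is chosen over an enoate with a base because the Ca nucleophile is then an enamine, which need not compete with the acidic nitromethyl group as an ester enolate would.

Key step: step 8

Remarks: the α-bromo ester and the enal made from it are carried as mixtures of epimers at the bromine-bearing carbon, so their SMILES leave that centre open. The Boc group of each protected aminoimidazole is drawn on the ring nitrogen next to C5–H; if it sat on the exocyclic nitrogen, nothing downstream would change, because the last step removes it. In step 12 one molecule of N-Boc-guanidine is built in per chloromethyl ketone, two in all.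

**Step 1**
Reactants: 1 but-2-yne-1,4-diol
Product: 2 4-(benzyloxy)but-2-yn-1-ol
Conditions: NaH (1.0 equiv), BnBr (0.5 equiv), Bu4NI (cat.), THF–DMF, 0 → 23 °C
Reagents that add atoms: benzyl bromide, BrCc1ccccc1
Why: Williamson etherification with the diol in excess and benzyl bromide limiting should give mainly the mono-ether, and unreacted diol is removed with water.

**Step 2**
Reactants: 2 4-(benzyloxy)but-2-yn-1-ol
Product: 3 (E)-4-(benzyloxy)but-2-en-1-ol
Conditions: NaAlH2(OCH2CH2OMe)2 (Red-Al), THF, 0 °C; aq. KNaC4H4O6 (potassium sodium tartrate)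
Reagents that add atoms: none
Why: Hydroxyl-directed trans-hydroalumination of the propargylic alcohol gives only the (E)-alkene, which the allylic alkylation needs because (Z)-allyl carbonates are known to react less selectively; 0 °C keeps the vinylalane from expelling benzyloxide to an allene.

**Step 3**
Reactants: 3 (E)-4-(benzyloxy)but-2-en-1-ol
Product: 4 (E)-4-(benzyloxy)but-2-en-1-yl methyl carbonate
Conditions: ClCO2Me, pyridine, CH2Cl2, 0 °C
Reagents that add atoms: methyl chloroformate, COC(=O)Cl
Why: O-acylation of the primary allylic alcohol installs the methyl carbonate, the usual leaving group for allylic substitution under [Ir(cod)Cl]2, which also releases methoxide as the base.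

**Step 4**
Reactants: 4 (E)-4-(benzyloxy)but-2-en-1-yl methyl carbonate; 5 dimethyl malonate
Product: 6 dimethyl 2-[(2R)-1-(benzyloxy)but-3-en-2-yl]propanedioate
Conditions: [Ir(cod)Cl]2 (2 mol %), BINOL-derived N,N-bis(1-phenylethyl)phosphoramidite (4 mol %, the enantiomer that leads to the R adduct, its antipode giving ent-6), 1,5,7-triazabicyclo[4.4.0]dec-5-ene (8 mol %), THF, 23 °C
Reagents that add atoms: none
Why: Asymmetric allylic alkylation catalysed by [Ir(cod)Cl]2 and the phosphoramidite, in which the metallacycle formed from the two under base ionises the linear carbonate and malonate attacks the substituted allyl terminus, should give the branched product and set Cc by ligand control.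

**Step 5**
Reactants: 6 dimethyl 2-[(2R)-1-(benzyloxy)but-3-en-2-yl]propanedioate
Product: 7 methyl (3S)-3-[(benzyloxy)methyl]pent-4-enoate
Conditions: LiCl, H2O, DMSO, 150 °C
Reagents that add atoms: none
Why: Krapcho dealkoxycarbonylation removes one malonate ester by chloride attack on its methyl group and loss of CO2; the stereocentre is β to the carbonyl and is not touched (the descriptor changes only because the priorities change).

**Step 6**
Reactants: 7 methyl (3S)-3-[(benzyloxy)methyl]pent-4-enoate
Product: 8 methyl (2RS,3S)-3-[(benzyloxy)methyl]-2-bromopent-4-enoate (both C2 epimers)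
Conditions: LiN(iPr)2, THF, −78 °C; NBS, −78 °C
Reagents that add atoms: N-bromosuccinimide, O=C1CCC(=O)N1Br
Why: Kinetic lithium enolate formation and electrophilic bromination at −78 °C, where the terminal alkene does not react; both C2 epimers form and both are used.

**Step 7**
Reactants: 8 methyl (2RS,3S)-3-[(benzyloxy)methyl]-2-bromopent-4-enoate; 9 (E)-but-2-enal
Product: 10 methyl (2RS,3S,4E)-3-[(benzyloxy)methyl]-2-bromo-6-oxohex-4-enoate
Conditions: second-generation Hoveyda–Grubbs catalyst RuCl2(H2IMes)(=CH-C6H4-2-OiPr) (5 mol %), 9 (5 equiv), CH2Cl2, 40 °C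
Reagents that add atoms: none
Why: Olefin cross-metathesis of the allylically branched terminal alkene with excess crotonaldehyde should give the (E)-enal with loss of propene under neutral conditions that spare the α-bromo ester.

**Step 8**
Reactants: 10 methyl (2RS,3S,4E)-3-[(benzyloxy)methyl]-2-bromo-6-oxohex-4-enoate; 11 nitromethane
Product: 13 methyl (1S,2R,3R,4S)-2-[(benzyloxy)methyl]-4-formyl-3-(nitromethyl)cyclobutane-1-carboxylate, via nitro aldehyde 12 (not isolated)
Conditions: MeNO2 (10 equiv), (S)-α,α-diphenylprolinol trimethylsilyl ether (20 mol %), PhCO2H (20 mol %), MeOH (0.05 M), 0 °C; then 2,6-lutidine (1.2 equiv), Bu4NBr (20 mol %), 40 °C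
Reagents that add atoms: none
Why: Proposed new method: the prolinol ether condenses with enal 10 to an iminium ion, nitronate adds to its β-carbon Cb, and the resulting enamine (neutral, and re-formed from aldehyde 12 whenever it is protonated) attacks the ester α-carbon Cd opposite to bromide, closing the four-membered ring by 4-exo-tet alkylation before hydrolysis returns the catalyst. The closest known reactions are the amine-catalysed addition of nitromethane to enals, the iminium–enamine Michael/α-alkylation cascades that convert enals and bromomalonates into cyclopropanes (3-exo-tet) and the amine-catalysed intramolecular α-alkylation of halo aldehydes (5-exo-tet); a 4-exo-tet closure in this manifold is the untested element. An enamine serves as the Ca nucleophile because an ester enolate could not be populated beside the far more acidic CH2NO2 group, whose nitronate would instead O-alkylate Cd to a six-membered cyclic nitronate, whereas an enamine has neither that acidity problem nor an oxygen through which to alkylate. Cb is set by the catalyst, which shields one face of the iminium ion (the S catalyst should deliver the 4S adduct, nitromethyl syn to benzyloxymethyl across Cb–Cc); Cd arises by inversion of whichever C2 epimer of 10 closes through the less crowded transition state, the epimers being interconverted by bromide exchange; Ca is set trans to both neighbours in the ring closure and stays correctable through its enamine. The step needs conjugate addition to outrun γ-deprotonation (dienamine formation followed by loss of bromide from Cd) and C-alkylation to outrun nitronate O-alkylation and N-alkylation of the catalyst: the first is served by excess nitromethane at 0 °C without added base, the second by adding only the weak, hindered base 2,6-lutidine, by dilution and by the bulk of the diarylprolinol ether.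

**Step 9**
Reactants: 13 methyl (1S,2R,3R,4S)-2-[(benzyloxy)methyl]-4-formyl-3-(nitromethyl)cyclobutane-1-carboxylate
Product: 15 dimethyl (1S,2S,3R,4R)-3-[(benzyloxy)methyl]-4-(nitromethyl)cyclobutane-1,2-dicarboxylate, via carboxylic acid 14 (not isolated)
Conditions: NaClO2, NaH2PO4, 2-methylbut-2-ene, t-BuOH/H2O, 0 → 23 °C; then TMSCHN2, PhMe/MeOH, 0 °C
Reagents that add atoms: sodium chlorite, [Na+].[O-]Cl=O; trimethylsilyldiazomethane, C[Si](C)(C)C=[N+]=[N-]
Why: Pinnick (chlorite) oxidation takes the aldehyde to the acid without touching the nitro group, and TMSCHN2 methylates it; as a trans-1,2-diester, 15 is also the point where any cis isomer carried over from step 8 could be equilibrated with NaOMe in MeOH.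

**Step 10**
Reactants: 15 dimethyl (1S,2S,3R,4R)-3-[(benzyloxy)methyl]-4-(nitromethyl)cyclobutane-1,2-dicarboxylate
Product: 17 dimethyl (1S,2S,3R,4R)-3-({[(benzyloxy)carbonyl]amino}methyl)-4-[(benzyloxy)methyl]cyclobutane-1,2-dicarboxylate, via primary amine 16 (not isolated)
Conditions: NiCl2·6H2O (0.3 equiv), NaBH4, MeOH, 0 °C; then CbzCl, NaHCO3, THF/H2O, 0 °C
Reagents that add atoms: benzyl chloroformate, O=C(Cl)OCc1ccccc1
Why: Reduction of the aliphatic nitro group by NaBH4 with NiCl2 (Ni2B formed in the flask) is followed at once by Schotten–Baumann acylation; no γ-lactam can form because the aminomethyl group and the neighbouring ester are trans on the four-membered ring, and the cold, prompt acylation forestalls the strained bridged lactam with the other ester.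

**Step 11**
Reactants: 17 dimethyl (1S,2S,3R,4R)-3-({[(benzyloxy)carbonyl]amino}methyl)-4-[(benzyloxy)methyl]cyclobutane-1,2-dicarboxylate
Product: 18 benzyl N-{[(1R,2S,3S,4R)-4-[(benzyloxy)methyl]-2,3-bis(2-chloroacetyl)cyclobutyl]methyl}carbamate
Conditions: ICH2Cl (6 equiv), MeLi·LiBr (6.5 equiv), THF, −78 °C; AcOH, −78 °C
Reagents that add atoms: chloroiodomethane, ClCI
Why: Halomethyllithium homologation of esters: chloromethyllithium, made by iodine–lithium exchange in the presence of the substrate, adds once to each methyl ester, and the tetrahedral adducts should persist at −78 °C until the acid quench releases the two chloromethyl ketones, the carbamate being masked as its lithium salt.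

**Step 12**
Reactants: 18 benzyl N-{[(1R,2S,3S,4R)-4-[(benzyloxy)methyl]-2,3-bis(2-chloroacetyl)cyclobutyl]methyl}carbamate; 19 tert-butyl N-carbamimidoylcarbamate (N-Boc-guanidine)
Product: 20 benzyl N-{[(1S,2S,3R,4R)-2,3-bis[2-amino-1-(tert-butoxycarbonyl)-1H-imidazol-4-yl]-4-[(benzyloxy)methyl]cyclobutyl]methyl}carbamate
Conditions: 19 (5 equiv: two molecules built in, the rest as base), NaI (20 mol %), DMF, 23 → 40 °C
Reagents that add atoms: tert-butyl N-carbamimidoylcarbamate (second molecule of 19), CC(C)(C)OC(=O)NC(N)=N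
Why: Condensation of an α-halo ketone with an acylguanidine (N-alkylation at CH2Cl, cyclisation onto the ketone, dehydration) takes place at each of the two chloromethyl ketones, so that 18 and two molecules of 19 give 20 with loss of two HCl and two H2O, the ketone carbon becoming C4 on the cyclobutane; Ca and Cd, enolisable until the rings aromatise, can only relax towards the all-trans arrangement.

**Step 13**
Reactants: 20 benzyl N-{[(1S,2S,3R,4R)-2,3-bis[2-amino-1-(tert-butoxycarbonyl)-1H-imidazol-4-yl]-4-[(benzyloxy)methyl]cyclobutyl]methyl}carbamate; 21 2,2,2-trichloro-1-(1H-pyrrol-2-yl)ethan-1-one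
Product: 23 N-{[(1S,2S,3R,4R)-2,3-bis[2-amino-1-(tert-butoxycarbonyl)-1H-imidazol-4-yl]-4-(hydroxymethyl)cyclobutyl]methyl}-1H-pyrrole-2-carboxamide, via amino alcohol 22 (not isolated)
Conditions: H2 (1 atm), Pd(OH)2/C, AcOH (2 equiv), EtOAc/EtOH, 23 °C; filter; then 21 (1.05 equiv), Na2CO3, DMF, 23 °C
Reagents that add atoms: none
Why: Hydrogenolysis cleaves the benzyl carbamate and the benzyl ether together, before any aryl bromide is present, and the trichloromethyl ketone then acylates only the primary amine (haloform-type acyl transfer), not the alcohol or the imidazole amino groups.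

**Step 14**
Reactants: 23 N-{[(1S,2S,3R,4R)-2,3-bis[2-amino-1-(tert-butoxycarbonyl)-1H-imidazol-4-yl]-4-(hydroxymethyl)cyclobutyl]methyl}-1H-pyrrole-2-carboxamide
Product: 24 N-{[(1R,2S,3S,4R)-4-(azidomethyl)-2,3-bis[2-amino-1-(tert-butoxycarbonyl)-1H-imidazol-4-yl]cyclobutyl]methyl}-1H-pyrrole-2-carboxamide
Conditions: PPh3, DIAD, (PhO)2P(O)N3, THF, 0 → 23 °C
Reagents that add atoms: diphenylphosphoryl azide, [N-]=[N+]=NP(=O)(Oc1ccccc1)Oc1ccccc1
Why: Mitsunobu azidation of the primary alcohol; the remaining N–H groups are too weakly acidic to compete as pronucleophiles, and the trans arrangement of the neighbouring substituents on the cyclobutane rules out intramolecular N-alkylation.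

**Step 15**
Reactants: 24 N-{[(1R,2S,3S,4R)-4-(azidomethyl)-2,3-bis[2-amino-1-(tert-butoxycarbonyl)-1H-imidazol-4-yl]cyclobutyl]methyl}-1H-pyrrole-2-carboxamide; 25 1-(4-bromo-1H-pyrrol-2-yl)-2,2,2-trichloroethan-1-one
Product: 27 N-{[(1R,2S,3S,4R)-2,3-bis[2-amino-1-(tert-butoxycarbonyl)-1H-imidazol-4-yl]-4-{[(1H-pyrrole-2-carbonyl)amino]methyl}cyclobutyl]methyl}-4-bromo-1H-pyrrole-2-carboxamide, via primary amine 26 (not isolated)
Conditions: PMe3, THF/H2O, 23 °C; then 25 (1.05 equiv), iPr2NEt, DMF, 23 °C
Reagents that add atoms: none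
Why: Staudinger reduction is non-hydrogenolytic, so the aryl bromide of the incoming acyl donor is safe, and the trichloromethyl ketone acylates the new primary amine as in step 13.

**Step 16**
Reactants: 27 N-{[(1R,2S,3S,4R)-2,3-bis[2-amino-1-(tert-butoxycarbonyl)-1H-imidazol-4-yl]-4-{[(1H-pyrrole-2-carbonyl)amino]methyl}cyclobutyl]methyl}-4-bromo-1H-pyrrole-2-carboxamide
Product: 28 desbromosceptrin
Conditions: TFA/CH2Cl2 (1:1), 0 → 23 °C; basic ion-exchange resin
Reagents that add atoms: none
Why: Acidolysis removes both Boc groups as CO2 and isobutene and leaves the amides and the four ring stereocentres, none of which is acid-labile, unchanged.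

**Compound list**

1 | but-2-yne-1,4-diol | OCC#CCO | starting material
2 | 4-(benzyloxy)but-2-yn-1-ol | OCC#CCOCc1ccccc1 | intermediate
3 | (E)-4-(benzyloxy)but-2-en-1-ol | OC/C=C/COCc1ccccc1 | intermediate
4 | (E)-4-(benzyloxy)but-2-en-1-yl methyl carbonate | COC(=O)OC/C=C/COCc1ccccc1 | intermediate
5 | dimethyl malonate | COC(=O)CC(=O)OC | starting material
6 | dimethyl 2-[(2R)-1-(benzyloxy)but-3-en-2-yl]propanedioate | C=C[C@@H](COCc1ccccc1)C(C(=O)OC)C(=O)OC | intermediate
7 | methyl (3S)-3-[(benzyloxy)methyl]pent-4-enoate | C=C[C@@H](COCc1ccccc1)CC(=O)OC | intermediate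
8 | methyl (2RS,3S)-3-[(benzyloxy)methyl]-2-bromopent-4-enoate (both C2 epimers) | C=C[C@@H](COCc1ccccc1)C(Br)C(=O)OC | intermediate
9 | (E)-but-2-enal (crotonaldehyde) | C/C=C/C=O | starting material
10 | methyl (2RS,3S,4E)-3-[(benzyloxy)methyl]-2-bromo-6-oxohex-4-enoate | O=C/C=C/[C@@H](COCc1ccccc1)C(Br)C(=O)OC | intermediate
11 | nitromethane | C[N+](=O)[O-] | starting material
12 | methyl (2RS,3S,4S)-3-[(benzyloxy)methyl]-2-bromo-4-(nitromethyl)-6-oxohexanoate | O=CC[C@H](C[N+](=O)[O-])[C@@H](COCc1ccccc1)C(Br)C(=O)OC | intermediate (not isolated)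
13 | methyl (1S,2R,3R,4S)-2-[(benzyloxy)methyl]-4-formyl-3-(nitromethyl)cyclobutane-1-carboxylate (all-trans) | O=C[C@H]1[C@H](C[N+](=O)[O-])[C@@H](COCc2ccccc2)[C@@H]1C(=O)OC | intermediate
14 | (1S,2S,3R,4R)-3-[(benzyloxy)methyl]-2-(methoxycarbonyl)-4-(nitromethyl)cyclobutane-1-carboxylic acid | OC(=O)[C@H]1[C@H](C[N+](=O)[O-])[C@@H](COCc2ccccc2)[C@@H]1C(=O)OC | intermediate (not isolated)
15 | dimethyl (1S,2S,3R,4R)-3-[(benzyloxy)methyl]-4-(nitromethyl)cyclobutane-1,2-dicarboxylate (all-trans) | COC(=O)[C@H]1[C@H](C[N+](=O)[O-])[C@@H](COCc2ccccc2)[C@@H]1C(=O)OC | intermediate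
16 | dimethyl (1S,2S,3R,4R)-3-(aminomethyl)-4-[(benzyloxy)methyl]cyclobutane-1,2-dicarboxylate | COC(=O)[C@H]1[C@H](CN)[C@@H](COCc2ccccc2)[C@@H]1C(=O)OC | intermediate (not isolated)
17 | dimethyl (1S,2S,3R,4R)-3-({[(benzyloxy)carbonyl]amino}methyl)-4-[(benzyloxy)methyl]cyclobutane-1,2-dicarboxylate | COC(=O)[C@H]1[C@H](CNC(=O)OCc2ccccc2)[C@@H](COCc2ccccc2)[C@@H]1C(=O)OC | intermediate
18 | benzyl N-{[(1R,2S,3S,4R)-4-[(benzyloxy)methyl]-2,3-bis(2-chloroacetyl)cyclobutyl]methyl}carbamate | ClCC(=O)[C@H]1[C@H](CNC(=O)OCc2ccccc2)[C@@H](COCc2ccccc2)[C@@H]1C(=O)CCl | intermediate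
19 | tert-butyl N-carbamimidoylcarbamate (N-Boc-guanidine) | CC(C)(C)OC(=O)NC(N)=N | starting material
20 | benzyl N-{[(1S,2S,3R,4R)-2,3-bis[2-amino-1-(tert-butoxycarbonyl)-1H-imidazol-4-yl]-4-[(benzyloxy)methyl]cyclobutyl]methyl}carbamate | CC(C)(C)OC(=O)n1cc(nc1N)[C@H]1[C@H](CNC(=O)OCc2ccccc2)[C@@H](COCc2ccccc2)[C@@H]1c1cn(C(=O)OC(C)(C)C)c(N)n1 | intermediate
21 | 2,2,2-trichloro-1-(1H-pyrrol-2-yl)ethan-1-one | O=C(c1ccc[nH]1)C(Cl)(Cl)Cl | starting material
22 | {(1R,2R,3S,4S)-4-(aminomethyl)-2,3-bis[2-amino-1-(tert-butoxycarbonyl)-1H-imidazol-4-yl]cyclobutyl}methanol | CC(C)(C)OC(=O)n1cc(nc1N)[C@H]1[C@H](CN)[C@@H](CO)[C@@H]1c1cn(C(=O)OC(C)(C)C)c(N)n1 | intermediate (not isolated)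
23 | N-{[(1S,2S,3R,4R)-2,3-bis[2-amino-1-(tert-butoxycarbonyl)-1H-imidazol-4-yl]-4-(hydroxymethyl)cyclobutyl]methyl}-1H-pyrrole-2-carboxamide | CC(C)(C)OC(=O)n1cc(nc1N)[C@H]1[C@H](CNC(=O)c2ccc[nH]2)[C@@H](CO)[C@@H]1c1cn(C(=O)OC(C)(C)C)c(N)n1 | intermediate
24 | N-{[(1R,2S,3S,4R)-4-(azidomethyl)-2,3-bis[2-amino-1-(tert-butoxycarbonyl)-1H-imidazol-4-yl]cyclobutyl]methyl}-1H-pyrrole-2-carboxamide | CC(C)(C)OC(=O)n1cc(nc1N)[C@H]1[C@H](CNC(=O)c2ccc[nH]2)[C@@H](CN=[N+]=[N-])[C@@H]1c1cn(C(=O)OC(C)(C)C)c(N)n1 | intermediate
25 | 1-(4-bromo-1H-pyrrol-2-yl)-2,2,2-trichloroethan-1-one | O=C(c1cc(Br)c[nH]1)C(Cl)(Cl)Cl | starting material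
26 | N-{[(1R,2S,3S,4R)-4-(aminomethyl)-2,3-bis[2-amino-1-(tert-butoxycarbonyl)-1H-imidazol-4-yl]cyclobutyl]methyl}-1H-pyrrole-2-carboxamide | CC(C)(C)OC(=O)n1cc(nc1N)[C@H]1[C@H](CNC(=O)c2ccc[nH]2)[C@@H](CN)[C@@H]1c1cn(C(=O)OC(C)(C)C)c(N)n1 | intermediate (not isolated)
27 | N-{[(1R,2S,3S,4R)-2,3-bis[2-amino-1-(tert-butoxycarbonyl)-1H-imidazol-4-yl]-4-{[(1H-pyrrole-2-carbonyl)amino]methyl}cyclobutyl]methyl}-4-bromo-1H-pyrrole-2-carboxamide | CC(C)(C)OC(=O)n1cc(nc1N)[C@H]1[C@H](CNC(=O)c2ccc[nH]2)[C@@H](CNC(=O)c2cc(Br)c[nH]2)[C@@H]1c1cn(C(=O)OC(C)(C)C)c(N)n1 | intermediate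
28 | desbromosceptrin, N-{[(1R,2S,3S,4R)-2,3-bis(2-amino-1H-imidazol-5-yl)-4-{[(1H-pyrrole-2-carbonyl)amino]methyl}cyclobutyl]methyl}-4-bromo-1H-pyrrole-2-carboxamide | Nc1ncc([C@H]2[C@H](CNC(=O)c3ccc[nH]3)[C@@H](CNC(=O)c3cc(Br)c[nH]3)[C@@H]2c2cnc(N)[nH]2)[nH]1 | target

**Step count**

Total: 16 steps. Longest linear sequence: 16 steps (the route is fully linear from 1).

**Steps most likely to fail**

Step 8 (proposed new method). The enamine ring closure may be too slow, so that loss of HBr through the dienamine, O-alkylation of Cd by the nitronate or N-alkylation of the catalyst consumes the material first. The fallback makes the two bonds in separate, known operations; it sets out from 7 and returns at 17. Cross-metathesis of 7 with crotonaldehyde 9 gives the bromine-free enal F1. The same prolinol ether adds nitromethane to it in the established way to give nitro aldehyde F2 (4S by catalyst control). Pinnick oxidation to acid F3 and methylation with TMSCHN2 give nitro adipate F4. Reduction with Zn/HCl keeps amine F5 protonated so that it cannot lactamise, and CbzCl/NaHCO3 then gives carbamate F6. LiN(iPr)2 (3.3 equiv, THF, −78 °C) followed by I2 closes Ca–Cd by intramolecular oxidative coupling of the bis-enolate (α-iodination, then 4-exo-tet alkylation in the flask), and NaOMe/MeOH equilibration should leave the all-trans diester 17.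

Step 11. Chloromethyllithium may add a second time once a tetrahedral adduct collapses, or may merely enolise the two hindered esters. The fallback brings the carbon in as a sulfoxonium ylide; it sets out from 17 and returns at 18. Me3S(O)I with KOtBu (THF, reflux) acylates dimethylsulfoxonium methylide with both esters to give bis(β-keto sulfoxonium ylide) F7, and anhydrous HCl (THF, 65 °C) displaces dimethyl sulfoxide from each protonated ylide to give the bis(chloromethyl ketone) 18.

Step 12. The double annulation may stall after one ring, or the chloro ketones may be lost to base-induced self-condensation before the guanidine has reacted twice. The fallback builds the imidazoles by the aminoketone–cyanamide condensation; it sets out from 18 and returns at 20. NaN(CHO)2 (MeCN, 60 °C) gives bis(diformylamide) F8; HCl in MeOH gives bis(aminomethyl ketone) dihydrochloride F9; cyanamide in water at pH 4.5 and 95 °C gives the unprotected bis(2-aminoimidazole) F10; Boc2O (2 equiv) on the ring nitrogens then gives 20.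

**Further compounds**

F1 | step 8 | methyl (3S,4E)-3-[(benzyloxy)methyl]-6-oxohex-4-enoate | O=C/C=C/[C@@H](COCc1ccccc1)CC(=O)OC
F2 | step 8 | methyl (3S,4S)-3-[(benzyloxy)methyl]-4-(nitromethyl)-6-oxohexanoate | O=CC[C@H](C[N+](=O)[O-])[C@@H](COCc1ccccc1)CC(=O)OC
F3 | step 8 | (3S,4S)-4-[(benzyloxy)methyl]-6-methoxy-3-(nitromethyl)-6-oxohexanoic acid | OC(=O)C[C@H](C[N+](=O)[O-])[C@@H](COCc1ccccc1)CC(=O)OC
F4 | step 8 | dimethyl (3S,4S)-3-[(benzyloxy)methyl]-4-(nitromethyl)hexanedioate | COC(=O)C[C@H](C[N+](=O)[O-])[C@@H](COCc1ccccc1)CC(=O)OC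
F5 | step 8 | dimethyl (3S,4S)-3-(aminomethyl)-4-[(benzyloxy)methyl]hexanedioate (handled as its hydrochloride) | COC(=O)C[C@H](CN)[C@@H](COCc1ccccc1)CC(=O)OC
F6 | step 8 | dimethyl (3S,4S)-3-({[(benzyloxy)carbonyl]amino}methyl)-4-[(benzyloxy)methyl]hexanedioate | COC(=O)C[C@H](CNC(=O)OCc1ccccc1)[C@@H](COCc1ccccc1)CC(=O)OC
F7 | step 11 | benzyl N-{[(1R,2S,3S,4R)-4-[(benzyloxy)methyl]-2,3-bis[2-(dimethyloxido-λ6-sulfanylidene)acetyl]cyclobutyl]methyl}carbamate | CS(C)(=O)=CC(=O)[C@H]1[C@H](CNC(=O)OCc2ccccc2)[C@@H](COCc2ccccc2)[C@@H]1C(=O)C=S(C)(C)=O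
F8 | step 12 | benzyl N-{[(1R,2S,3S,4R)-4-[(benzyloxy)methyl]-2,3-bis[2-(diformylamino)acetyl]cyclobutyl]methyl}carbamate | O=CN(C=O)CC(=O)[C@H]1[C@H](CNC(=O)OCc2ccccc2)[C@@H](COCc2ccccc2)[C@@H]1C(=O)CN(C=O)C=O
F9 | step 12 | benzyl N-{[(1R,2S,3S,4R)-2,3-bis(2-aminoacetyl)-4-[(benzyloxy)methyl]cyclobutyl]methyl}carbamate dihydrochloride | NCC(=O)[C@H]1[C@H](CNC(=O)OCc2ccccc2)[C@@H](COCc2ccccc2)[C@@H]1C(=O)CN.Cl.Cl
F10 | step 12 | benzyl N-{[(1S,2S,3R,4R)-2,3-bis(2-amino-1H-imidazol-4-yl)-4-[(benzyloxy)methyl]cyclobutyl]methyl}carbamate | Nc1nc(c[nH]1)[C@H]1[C@H](CNC(=O)OCc2ccccc2)[C@@H](COCc2ccccc2)[C@@H]1c1c[nH]c(N)n1
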